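## Analysis of the target

Target 25 is a daucane sesquiterpenoid monoester. A cyclopentane (C1–C5) is trans-fused through the C1–C5 bond to a cycloheptane (C1, C5, C6–C10). C1 carries the angular methyl (C15), C4 a tertiary hydroxyl and the isopropyl group, C6 the 3-methylbutanoate, C8 an exocyclic methylidene (C14), and C9 and C10 a diol.

There are six stereocentres, (1S,4R,5S,6S,9R,10S). The C1 methyl and C5–H are trans. The C4 hydroxyl lies on the methyl face. The oxygens at C6, C9 and C10 all lie on the opposite face, so the 9,10-diol is cis and the C10 hydroxyl is anti to the neighbouring methyl.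

The ester can migrate to or be cleaved beside three free hydroxyls under basic conditions. The tertiary carbinol can eliminate under acid. The exocyclic alkene sits next to an allylic carbinol and can move into conjugation while C10 is a ketone.

The difficulty lies in the quaternary ring-fusion carbon C1 flanked by oxygenated carbons, in two contiguous stereotriads (C4–C5–C6 and C1–C10–C9), in closing a seven-membered ring, and in acylating only one of four hydroxyls.

The strategy rests on the run C4(O)–C5(H)–C1(CH3) with the oxygenated C6 on C5. Read as a cyclopentanone, C4 is the carbonyl carbon, C5 its α-carbon, C1 the β-carbon and C6 an aldol carbinol. β-Methylation of a 3-substituted cyclopentenone with α-aldol trapping therefore creates C1, C5 and C6 in one operation. The carbonyl is left for the isopropyl group, the C1 substituent becomes C10, and an alkyne on the aldehyde carries C7, C8 and C14.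

## Retrosynthetic reasoning

**C10–H and C9–O.** Target 25 is the bis-desilylated form of 24. In 24 the C10–H bond is cut, which leads to the α-silyloxy ketone 23 and, after removing the silyl group, to ketol 22. The C9–O bond of 22 is cut next, giving ketone 20 through its dienolate 21. C9 is the only enolisable position of the C10 ketone, so the site of hydroxylation is fixed. The same ketone then serves to set C10. The forward steps must deliver oxygen to C9 anti to the methyl and hydride to C10 anti to the C9 oxygen.

**C8–C9.** The seven-membered ring of 20 is opened at C8–C9, giving enol ether–alkyne 19. This bond joins two arms that sit trans on the cyclopentane. Its formation by carbon attack of an enol ether on a terminal alkyne gives the methylidene and the C10 ketone directly and creates no stereocentre, so it can stand late. Cutting C6–C7 or C9–C10 instead would break the ring beside stereocentres. The forward reaction has to attack in the exo sense and be faster than loss of the enol ether.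

**C9–C10.** Enol ether 19 comes from methyl ketone 18. Its methyl carbon (C9) is removed, leading back through carbinol 17 to aldehyde 16 and primary alcohol 15. The gain is that C1 needs only a small oxygenated one-carbon substituent when the quaternary centre is made.

**C6 ester C–O.** Alcohol 15 arises from 14 by removing the two silyl groups, and 14 from diol 13 by acylation. The ester is placed here because in 13 the C6 hydroxyl is the only secondary one; after C9 and C10 are oxygenated, three secondary hydroxyls would compete. The ester also masks the homopropargylic oxygen, which would otherwise add to the alkyne during ring closure.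

**C4–isopropyl.** Diol 13 is cut at the C4–isopropyl bond, giving ketone 12. The forward addition has to come from the face opposite the C5 side chain and must avoid enolisation and retro-aldol cleavage.

**C1–CH3 and C5–C6 (key).** Aldol 12 is cut at both bonds that flank the C4 carbonyl, giving enone 6, the methyl donor 9 and aldehyde 8. One enolate links the two bond formations, three stereocentres are set, and the fragments are simple.

**Fragments.** Enone 6 is the silyl ether of 5, which comes from acetal 4. Acetal 4 is cut at the ring–CH2O bond into stannane 1 and vinylogous ester 2 (through adduct 3). The one-carbon unit is carried as an acetal because an α-silyloxy carbanion would rearrange by silyl shift from oxygen to carbon; the silyl group is therefore put on afterwards. Aldehyde 8 is the oxidation product of alcohol 7.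

## Alternatives that were turned down

**Alternative 1:** The seven-membered ring is cut at C7–C8 and C1–C10, a formal (4+3) disconnection. The fragments are vinylcyclopentene A1 (C1 methyl on the ring alkene, C4 as its ethylene ketal) and vinyldiazoacetate A2. Rh2(S-DOSP)4, dirhodium tetrakis[(S)-N-(dodecylbenzenesulfonyl)prolinate], or its enantiomer would cyclopropanate the vinyl group of A1 with the carbenoid from A2. The cis-divinylcyclopropane would then undergo Cope rearrangement to dienoate A3.
- For: the ring, the quaternary C1 and the absolute configuration come from one catalytic step and two small fragments. This is more economical in ring construction than the chosen route, which closes the ring separately in step 13.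
- Against: the Cope step has to form the quaternary centre from a fully substituted alkene terminus. A3 has C10 as an unactivated methylene beside the quaternary carbon, so the cis-diol must be made late by allylic oxidation. C14 arrives as an ester on an endocyclic C8=C9 alkene and must be deoxygenated and moved to the exocyclic position. C4, C5 and C6 remain to be set.
- Comparison: the chosen strategy is weaker in ring-forming economy but starts with C4, C6 and C10 oxygenated and with C8 and C14 at the right oxidation level.

**Alternative 2:** The C1–C5 bond is traced to a 1,2-shift in decalin mesylate A4, a cis-fused decalin from the Wieland–Miescher ketone. In A4, C1 is bonded to the tertiary carbinol carbon C6 and C5 carries the mesylate. KOt-Bu would deprotonate the C6 hydroxyl, and C1 would migrate from C6 to C5 with loss of mesylate. One ring contracts to the cyclopentane and the other expands to the cycloheptanone, giving hydroazulenone A5.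
- For: the shift is stereospecific (migrating bond anti to the leaving group, inversion at C5). The trans fusion is therefore more certain than the facial bias that sets C5 in step 5. C1 comes from a cheap enantiopure building block.
- Against: A4 needs a long sequence before the key step. A5 has C7, C8 and C9 as bare methylenes, so C14 must be attached at C8, which is β to both carbonyls, and C9 must be hydroxylated. C6 must still be reduced to the correct carbinol.
- Comparison: the chosen strategy gives up the stereospecificity at C5. In return it sets C6 as a defined carbinol and brings in C7, C8 and C14 with the aldehyde.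

**Alternative 3:** The C8–C9 bond is cut, giving enol ether–alkyne A6. A cationic monovalent gold complex such as (Ph3P)AuNTf2 would activate the alkyne for 7-exo-dig attack by C9 and give methylidenecycloheptanone A7.
- For: neutral conditions, tolerance of the ester, and formation of ring, methylidene and C10 ketone in one step.
- Against, as the step on which the plan rests: it forms no stereocentre and does not say how the cyclopentane of A6, with C1, C4, C5 and C6, is made. The risk of a seven-membered ring closure would sit at the end with nothing else gained.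
- Comparison: on the ring closure the two plans are equal. A6 and A7 are the same structures as 19 and 20, and the chosen route uses this closure in step 13. The chosen strategy adds the three-component step that builds the cyclopentane with three stereocentres early.

Key step: step 5

## Route

Remark: bicyclic compounds are numbered as in daucane (C1–C10 in the rings, C11–C13 isopropyl, C14 on C8, C15 on C1); monocyclic intermediates carry cyclopentane names.

Step 1
Reactants: 1 tributyl[(methoxymethoxy)methyl]stannane; 2 3-ethoxycyclopent-2-en-1-one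
Product: 4 3-[(methoxymethoxy)methyl]cyclopent-2-en-1-one, via lithium alkoxide adduct 3 (not isolated)
Conditions: n-BuLi, THF, −78 °C; then 2, −78 → 0 °C; then 1 M HCl aq, rt
Reagents that add atoms: water, O
Why: Tin–lithium exchange gives the acetal-protected hydroxymethyllithium, which adds 1,2 to the vinylogous ester; aqueous acid then hydrolyses the enol ether and eliminates the tertiary hydroxyl (Stork–Danheiser transposition), and the acetal survives the brief dilute acid.

Step 2
Reactants: 4 3-[(methoxymethoxy)methyl]cyclopent-2-en-1-one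
Product: 5 3-(hydroxymethyl)cyclopent-2-en-1-one
Conditions: conc. HCl (cat.), MeOH, 50 °C
Reagents that add atoms: none
Why: Acid-catalysed transacetalisation to methanol removes the methoxymethyl group as dimethoxymethane; the simple enone tolerates these conditions.

Step 3
Reactants: 5 3-(hydroxymethyl)cyclopent-2-en-1-one
Product: 6 3-{[tert-butyl(dimethyl)silyl]oxymethyl}cyclopent-2-en-1-one
Conditions: TBSCl, imidazole, DMF, 0 °C → rt
Reagents that add atoms: tert-butyl(chloro)dimethylsilane, CC(C)(C)[Si](C)(C)Cl
Why: Imidazole-promoted silylation of a primary alcohol.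

Step 4
Reactants: 7 4-(trimethylsilyl)but-3-yn-1-ol
Product: 8 4-(trimethylsilyl)but-3-ynal
Conditions: Dess–Martin periodinane, CH2Cl2, 0 °C → rt; rapid filtration, used at once
Reagents that add atoms: none
Why: Dess–Martin oxidation is neutral and fast, which matters because this β,γ-acetylenic aldehyde isomerises to the allenyl aldehyde with base.

Step 5
Reactants: 6 3-{[tert-butyl(dimethyl)silyl]oxymethyl}cyclopent-2-en-1-one; 9 trimethylaluminium; 8 4-(trimethylsilyl)but-3-ynal
Product: 12 (2S,3S)-3-{[tert-butyl(dimethyl)silyl]oxymethyl}-2-[(1S)-1-hydroxy-4-(trimethylsilyl)but-3-yn-1-yl]-3-methylcyclopentan-1-one, via dimethylaluminium enolate 10 (not isolated), via lithium aluminate enolate 11 (not isolated)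
Conditions: Cu(OTf)2 (5 mol %), chiral sulfonate-bearing N-heterocyclic carbene (from its imidazolinium salt and Ag2O, 5 mol %; the enantiomer that gives (S)-C1), 9 (1.5 equiv), THF, −78 °C; then MeLi (1.5 equiv), −78 °C; then 8 (2 equiv), −78 °C; aq. NH4Cl
Reagents that add atoms: none
Why: Me3Al reduces Cu(OTf)2 to a monovalent copper methyl species bound to the chiral carbene, which adds to the enone face chosen by the ligand (trivalent copper β-adduct, then reductive elimination), forming C1–CH3 and, after transmetalation, aluminium enolate 10. MeLi converts 10 into the more nucleophilic aluminate 11, which adds through C5 to aldehyde 8 in a closed six-membered chair transition state and forms C5–C6. The closest known reaction type is the copper–carbene-catalysed enantioselective addition of trialkylaluminium reagents to β-substituted cyclopentenones with trapping of the aluminium enolate by an electrophile. No ring is closed. C1 (S) is set by the catalyst; C5 (S) by approach of the aldehyde to the enolate face anti to the larger silyloxymethyl group on the neighbouring quaternary carbon; C6 (S) by the chair transition state of the ring-locked (E)-enolate with the aldehyde substituent equatorial, which gives the anti aldol. The step needs 1,4- over 1,2-methyl transfer (secured by copper catalysis), enolate addition over methyl transfer from aluminium to the aldehyde (secured by ate formation at −78 °C, which ties residual Me3Al up as LiAlMe4), and addition faster than proton transfer from the acidic propargylic CH2 of 8 (low temperature, low basicity of the aluminate).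

Step 6
Reactants: 12 (2S,3S)-3-{[tert-butyl(dimethyl)silyl]oxymethyl}-2-[(1S)-1-hydroxy-4-(trimethylsilyl)but-3-yn-1-yl]-3-methylcyclopentan-1-one
Product: 13 (1R,2S,3S)-3-{[tert-butyl(dimethyl)silyl]oxymethyl}-2-[(1S)-1-hydroxy-4-(trimethylsilyl)but-3-yn-1-yl]-3-methyl-1-(propan-2-yl)cyclopentan-1-ol
Conditions: i-PrMgCl (3.5 equiv), CeCl3 (anhydrous, 3.5 equiv), THF, −78 → −20 °C; aq. NH4Cl
Reagents that add atoms: isopropylmagnesium chloride, CC(C)[Mg]Cl
Why: The weakly basic organocerium reagent first deprotonates the C6 hydroxyl and then adds to the hindered, enolisable ketone instead of enolising or reducing it. Addition should occur on the face carrying C5–H, anti to the C5 side chain, which places the new hydroxyl cis to that chain (4R in daucane numbering).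

Step 7
Reactants: 13 (1R,2S,3S)-3-{[tert-butyl(dimethyl)silyl]oxymethyl}-2-[(1S)-1-hydroxy-4-(trimethylsilyl)but-3-yn-1-yl]-3-methyl-1-(propan-2-yl)cyclopentan-1-ol
Product: 14 (1R,2S,3S)-3-{[tert-butyl(dimethyl)silyl]oxymethyl}-3-methyl-2-[(1S)-1-(3-methylbutanoyloxy)-4-(trimethylsilyl)but-3-yn-1-yl]-1-(propan-2-yl)cyclopentan-1-ol
Conditions: 3-methylbutanoyl chloride, pyridine, DMAP (cat.), CH2Cl2, 0 °C → rt
Reagents that add atoms: 3-methylbutanoyl chloride, CC(C)CC(=O)Cl
Why: Acylation distinguishes the secondary C6 hydroxyl from the tertiary C4 hydroxyl. Placing the final ester here, while C6–OH is the only acylable hydroxyl, avoids any late differentiation and masks the homopropargylic oxygen for step 13.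

Step 8
Reactants: 14 (1R,2S,3S)-3-{[tert-butyl(dimethyl)silyl]oxymethyl}-3-methyl-2-[(1S)-1-(3-methylbutanoyloxy)-4-(trimethylsilyl)but-3-yn-1-yl]-1-(propan-2-yl)cyclopentan-1-ol
Product: 15 (1R,2S,3S)-3-(hydroxymethyl)-3-methyl-2-[(1S)-1-(3-methylbutanoyloxy)but-3-yn-1-yl]-1-(propan-2-yl)cyclopentan-1-ol
Conditions: TBAF (3 equiv), AcOH (3 equiv), THF, 0 °C → rt
Reagents that add atoms: none
Why: Fluoride cleaves the primary O–Si bond and the C(sp)–Si bond in one operation; AcOH keeps the medium near neutral so that the ester neither migrates to the new primary hydroxyl nor is cleaved.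

Step 9
Reactants: 15 (1R,2S,3S)-3-(hydroxymethyl)-3-methyl-2-[(1S)-1-(3-methylbutanoyloxy)but-3-yn-1-yl]-1-(propan-2-yl)cyclopentan-1-ol
Product: 16 (1S,2S,3R)-3-hydroxy-1-methyl-2-[(1S)-1-(3-methylbutanoyloxy)but-3-yn-1-yl]-3-(propan-2-yl)cyclopentane-1-carbaldehyde
Conditions: Dess–Martin periodinane, NaHCO3, CH2Cl2, 0 °C → rt
Reagents that add atoms: none
Why: Dess–Martin oxidation of the only oxidisable hydroxyl (the tertiary one is inert). The aldehyde has no α-hydrogen and cannot form a lactol with the C4 hydroxyl, which lies on the opposite ring face.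

Step 10
Reactants: 16 (1S,2S,3R)-3-hydroxy-1-methyl-2-[(1S)-1-(3-methylbutanoyloxy)but-3-yn-1-yl]-3-(propan-2-yl)cyclopentane-1-carbaldehyde
Product: 17 (1R,2S,3S)-3-(1-hydroxyethyl)-3-methyl-2-[(1S)-1-(3-methylbutanoyloxy)but-3-yn-1-yl]-1-(propan-2-yl)cyclopentan-1-ol (both epimers at the hydroxyethyl carbon)
Conditions: MeMgBr (3 equiv), THF, −78 °C; aq. NH4Cl at −78 °C
Reagents that add atoms: methylmagnesium bromide, C[Mg]Br
Why: At −78 °C the Grignard reagent adds to the aldehyde far faster than to the hindered ester; one equivalent is consumed by the tertiary hydroxyl, and the cold quench limits a 1,3-acyl shift. The configuration of the new carbinol is irrelevant because step 11 oxidises it.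

Step 11
Reactants: 17 (1R,2S,3S)-3-(1-hydroxyethyl)-3-methyl-2-[(1S)-1-(3-methylbutanoyloxy)but-3-yn-1-yl]-1-(propan-2-yl)cyclopentan-1-ol
Product: 18 1-[(1S,2S,3R)-3-hydroxy-1-methyl-2-[(1S)-1-(3-methylbutanoyloxy)but-3-yn-1-yl]-3-(propan-2-yl)cyclopentyl]ethan-1-one
Conditions: Dess–Martin periodinane, NaHCO3, CH2Cl2, rt
Reagents that add atoms: none
Why: Dess–Martin oxidation of the secondary alcohol to the methyl ketone under buffered conditions; both carbinol epimers converge.

Step 12
Reactants: 18 1-[(1S,2S,3R)-3-hydroxy-1-methyl-2-[(1S)-1-(3-methylbutanoyloxy)but-3-yn-1-yl]-3-(propan-2-yl)cyclopentyl]ethan-1-one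
Product: 19 triethyl({1-[(1S,2S,3R)-1-methyl-2-[(1S)-1-(3-methylbutanoyloxy)but-3-yn-1-yl]-3-(propan-2-yl)-3-(triethylsilyloxy)cyclopentyl]ethenyl}oxy)silane
Conditions: TESOTf (3 equiv), Et3N (5 equiv), CH2Cl2, −78 → 0 °C
Reagents that add atoms: triethylsilyl trifluoromethanesulfonate, CC[Si](CC)(CC)OS(=O)(=O)C(F)(F)F
Why: Soft enolisation gives the only possible enol ether, because the other α-carbon is quaternary. The tertiary C4 hydroxyl is silylated in the same operation, which keeps it from adding to the alkyne in step 13; the ester α-hydrogens are not acidic enough to react.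

Step 13
Reactants: 19 triethyl({1-[(1S,2S,3R)-1-methyl-2-[(1S)-1-(3-methylbutanoyloxy)but-3-yn-1-yl]-3-(propan-2-yl)-3-(triethylsilyloxy)cyclopentyl]ethenyl}oxy)silane
Product: 20 (1S,4R,5S,6S)-6-(3-methylbutanoyloxy)-4-(triethylsilyloxy)dauc-8(14)-en-10-one
Conditions: (Ph3P)AuNTf2 (5 mol %), t-BuOH (1.5 equiv), 4 Å MS, CH2Cl2, rt
Reagents that add atoms: none
Why: Cationic monovalent gold activates the terminal alkyne, and the enol ether carbon C9 attacks the internal carbon C8 anti to gold (7-exo-dig carbocyclisation of a silyl enol ether, a known gold-catalysed reaction type). t-BuOH takes up the silyl group and supplies the proton for protodeauration, leaving the C8 methylidene and the C10 ketone. The trans arrangement of the two arms on the cyclopentane holds C8 and C9 close and gives the trans-fused ring; no stereocentre is formed.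

Step 14
Reactants: 20 (1S,4R,5S,6S)-6-(3-methylbutanoyloxy)-4-(triethylsilyloxy)dauc-8(14)-en-10-one
Product: 22 (1S,4R,5S,6S,9R)-9-hydroxy-6-(3-methylbutanoyloxy)-4-(triethylsilyloxy)dauc-8(14)-en-10-one, via potassium dienolate 21 (not isolated)
Conditions: KN(SiMe3)2 (1.1 equiv), THF, −78 °C; then 3-phenyl-2-(phenylsulfonyl)oxaziridine (1.3 equiv), −78 °C; aq. NH4Cl at −78 °C
Reagents that add atoms: 3-phenyl-2-(phenylsulfonyl)oxaziridine, O=S(=O)(c1ccccc1)N1OC1c1ccccc1
Why: Only C9 carries α-hydrogens, so a single extended enolate forms, and metal dienolates react with N-sulfonyloxaziridines at the α-carbon (enolate hydroxylation), not at the γ-terminus. The oxidant should approach C9 anti to the pseudo-axial C1 methyl, giving 9R. A cold quench limits ketol tautomerisation and migration of the alkene into conjugation.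

Step 15
Reactants: 22 (1S,4R,5S,6S,9R)-9-hydroxy-6-(3-methylbutanoyloxy)-4-(triethylsilyloxy)dauc-8(14)-en-10-one
Product: 23 (1S,4R,5S,6S,9R)-9-(tert-butyldimethylsilyloxy)-6-(3-methylbutanoyloxy)-4-(triethylsilyloxy)dauc-8(14)-en-10-one
Conditions: TBSOTf, 2,6-lutidine, CH2Cl2, −78 °C
Reagents that add atoms: tert-butyldimethylsilyl trifluoromethanesulfonate, CC(C)(C)[Si](C)(C)OS(=O)(=O)C(F)(F)F
Why: At −78 °C silylation of the hydroxyl is faster than enol silylation of the ketone. The bulky ether stops ketol tautomerisation and shields the face of the C10 carbonyl on which the C9 oxygen lies.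

Step 16
Reactants: 23 (1S,4R,5S,6S,9R)-9-(tert-butyldimethylsilyloxy)-6-(3-methylbutanoyloxy)-4-(triethylsilyloxy)dauc-8(14)-en-10-one
Product: 24 (1S,4R,5S,6S,9R,10S)-9-(tert-butyldimethylsilyloxy)-10-hydroxy-4-(triethylsilyloxy)dauc-8(14)-en-6-yl 3-methylbutanoate
Conditions: Li(s-Bu)3BH (L-Selectride), THF, −78 °C; aq. NH4Cl
Reagents that add atoms: none
Why: The bulky trialkylborohydride cannot be guided by the silylated C9 oxygen and should attack C10 along the equatorial trajectory, anti to the neighbouring silyloxy group (Felkin–Anh control by the polar α-substituent), as such hydrides generally do even past an axial α-methyl group. This gives the axial C10 hydroxyl cis to the C9 oxygen (10S); the ester is not reduced at −78 °C.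

Step 17
Reactants: 24 (1S,4R,5S,6S,9R,10S)-9-(tert-butyldimethylsilyloxy)-10-hydroxy-4-(triethylsilyloxy)dauc-8(14)-en-6-yl 3-methylbutanoate
Product: 25 (1S,4R,5S,6S,9R,10S)-4,9,10-trihydroxydauc-8(14)-en-6-yl 3-methylbutanoate
Conditions: HF·pyridine, pyridine, THF, 0 °C → rt
Reagents that add atoms: none
Why: Buffered acidic fluoride removes the tertiary triethylsilyl and the secondary tert-butyldimethylsilyl ether without base, so the ester should stay on C6 and the allylic diol and exocyclic alkene should not isomerise.

## Compound list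

1 | tributyl[(methoxymethoxy)methyl]stannane | CCCC[Sn](CCCC)(CCCC)COCOC | starting material
2 | 3-ethoxycyclopent-2-en-1-one | CCOC1=CC(=O)CC1 | starting material
3 | lithium 3-ethoxy-1-[(methoxymethoxy)methyl]cyclopent-2-en-1-olate (racemic) | [Li]OC1(COCOC)C=C(OCC)CC1 | intermediate
4 | 3-[(methoxymethoxy)methyl]cyclopent-2-en-1-one | COCOCC1=CC(=O)CC1 | intermediate
5 | 3-(hydroxymethyl)cyclopent-2-en-1-one | OCC1=CC(=O)CC1 | intermediate
6 | 3-{[tert-butyl(dimethyl)silyl]oxymethyl}cyclopent-2-en-1-one | O=C1C=C(CO[Si](C)(C)C(C)(C)C)CC1 | intermediate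
7 | 4-(trimethylsilyl)but-3-yn-1-ol | C[Si](C)(C)C#CCCO | starting material
8 | 4-(trimethylsilyl)but-3-ynal | C[Si](C)(C)C#CCC=O | intermediate
9 | trimethylaluminium | C[Al](C)C | starting material
10 | dimethylaluminium (3S)-3-{[tert-butyl(dimethyl)silyl]oxymethyl}-3-methylcyclopent-1-en-1-olate | C[Al](C)OC1=C[C@](C)(CC1)CO[Si](C)(C)C(C)(C)C | intermediate
11 | lithium trimethyl[(3S)-3-{[tert-butyl(dimethyl)silyl]oxymethyl}-3-methylcyclopent-1-en-1-olato]aluminate | [Li+].C[Al-](C)(C)OC1=C[C@](C)(CC1)CO[Si](C)(C)C(C)(C)C | intermediate
12 | (2S,3S)-3-{[tert-butyl(dimethyl)silyl]oxymethyl}-2-[(1S)-1-hydroxy-4-(trimethylsilyl)but-3-yn-1-yl]-3-methylcyclopentan-1-one | C[Si](C)(C)C#CC[C@H](O)[C@@H]2[C@](C)(CCC2=O)CO[Si](C)(C)C(C)(C)C | intermediate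
13 | (1R,2S,3S)-3-{[tert-butyl(dimethyl)silyl]oxymethyl}-2-[(1S)-1-hydroxy-4-(trimethylsilyl)but-3-yn-1-yl]-3-methyl-1-(propan-2-yl)cyclopentan-1-ol | C[Si](C)(C)C#CC[C@H](O)[C@@H]2[C@](C)(CC[C@@]2(O)C(C)C)CO[Si](C)(C)C(C)(C)C | intermediate
14 | (1R,2S,3S)-3-{[tert-butyl(dimethyl)silyl]oxymethyl}-3-methyl-2-[(1S)-1-(3-methylbutanoyloxy)-4-(trimethylsilyl)but-3-yn-1-yl]-1-(propan-2-yl)cyclopentan-1-ol | C[Si](C)(C)C#CC[C@H](OC(=O)CC(C)C)[C@@H]2[C@](C)(CC[C@@]2(O)C(C)C)CO[Si](C)(C)C(C)(C)C | intermediate
15 | (1R,2S,3S)-3-(hydroxymethyl)-3-methyl-2-[(1S)-1-(3-methylbutanoyloxy)but-3-yn-1-yl]-1-(propan-2-yl)cyclopentan-1-ol | C#CC[C@H](OC(=O)CC(C)C)[C@@H]2[C@](C)(CC[C@@]2(O)C(C)C)CO | intermediate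
16 | (1S,2S,3R)-3-hydroxy-1-methyl-2-[(1S)-1-(3-methylbutanoyloxy)but-3-yn-1-yl]-3-(propan-2-yl)cyclopentane-1-carbaldehyde | C#CC[C@H](OC(=O)CC(C)C)[C@@H]2[C@](C)(CC[C@@]2(O)C(C)C)C=O | intermediate
17 | (1R,2S,3S)-3-(1-hydroxyethyl)-3-methyl-2-[(1S)-1-(3-methylbutanoyloxy)but-3-yn-1-yl]-1-(propan-2-yl)cyclopentan-1-ol (both epimers at the hydroxyethyl carbon) | C#CC[C@H](OC(=O)CC(C)C)[C@@H]2[C@](C)(CC[C@@]2(O)C(C)C)C(C)O | intermediate
18 | 1-[(1S,2S,3R)-3-hydroxy-1-methyl-2-[(1S)-1-(3-methylbutanoyloxy)but-3-yn-1-yl]-3-(propan-2-yl)cyclopentyl]ethan-1-one | C#CC[C@H](OC(=O)CC(C)C)[C@@H]2[C@](C)(CC[C@@]2(O)C(C)C)C(C)=O | intermediate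
19 | triethyl({1-[(1S,2S,3R)-1-methyl-2-[(1S)-1-(3-methylbutanoyloxy)but-3-yn-1-yl]-3-(propan-2-yl)-3-(triethylsilyloxy)cyclopentyl]ethenyl}oxy)silane | C#CC[C@H](OC(=O)CC(C)C)[C@@H]2[C@](C)(CC[C@@]2(O[Si](CC)(CC)CC)C(C)C)C(=C)O[Si](CC)(CC)CC | intermediate
20 | (1S,4R,5S,6S)-6-(3-methylbutanoyloxy)-4-(triethylsilyloxy)dauc-8(14)-en-10-one | C=C1C[C@H](OC(=O)CC(C)C)[C@@H]2[C@](C)(CC[C@@]2(O[Si](CC)(CC)CC)C(C)C)C(=O)C1 | intermediate
21 | potassium (1S,4R,5S,6S)-6-(3-methylbutanoyloxy)-4-(triethylsilyloxy)dauca-8(14),9-dien-10-olate | C=C1C[C@H](OC(=O)CC(C)C)[C@@H]2[C@](C)(CC[C@@]2(O[Si](CC)(CC)CC)C(C)C)C(O[K])=C1 | intermediate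
22 | (1S,4R,5S,6S,9R)-9-hydroxy-6-(3-methylbutanoyloxy)-4-(triethylsilyloxy)dauc-8(14)-en-10-one | C=C1C[C@H](OC(=O)CC(C)C)[C@@H]2[C@](C)(CC[C@@]2(O[Si](CC)(CC)CC)C(C)C)C(=O)[C@@H]1O | intermediate
23 | (1S,4R,5S,6S,9R)-9-(tert-butyldimethylsilyloxy)-6-(3-methylbutanoyloxy)-4-(triethylsilyloxy)dauc-8(14)-en-10-one | C=C1C[C@H](OC(=O)CC(C)C)[C@@H]2[C@](C)(CC[C@@]2(O[Si](CC)(CC)CC)C(C)C)C(=O)[C@@H]1O[Si](C)(C)C(C)(C)C | intermediate
24 | (1S,4R,5S,6S,9R,10S)-9-(tert-butyldimethylsilyloxy)-10-hydroxy-4-(triethylsilyloxy)dauc-8(14)-en-6-yl 3-methylbutanoate | C=C1C[C@H](OC(=O)CC(C)C)[C@@H]2[C@](C)(CC[C@@]2(O[Si](CC)(CC)CC)C(C)C)[C@H](O)[C@@H]1O[Si](C)(C)C(C)(C)C | intermediate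
25 | (1S,4R,5S,6S,9R,10S)-4,9,10-trihydroxydauc-8(14)-en-6-yl 3-methylbutanoate | C=C1C[C@H](OC(=O)CC(C)C)[C@@H]2[C@](C)(CC[C@@]2(O)C(C)C)[C@H](O)[C@@H]1O | target

## Step count and least certain steps

Total: 17 steps. Longest linear sequence: 16 steps (steps 1–3 and 5–17); step 4 is a one-step branch.

**Step 5 (key).** Three things may go wrong. Methyl transfer to the β-carbon, which carries a Lewis-basic silyloxymethyl group, may be slow or poorly enantioselective. In the aldol stage, methyl transfer from aluminium to the aldehyde or proton transfer from the acidic propargylic CH2 of 8 may outrun C–C bond formation. Facial discrimination at C5 between methyl and silyloxymethyl may be weak, so that C5 epimers form. The fallback separates the two bond formations. It sets out from 6 and 9: after the conjugate addition, enolate 10 is trapped with TMSOTf and Et3N to give the trimethylsilyl enol ether F1, which is isolated. MeLi in THF then releases the lithium enolate, ZnCl2 converts it to the less basic zinc enolate, and addition of 8 at −78 °C through a closed transition state returns to 12.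

**Step 13.** The seven-membered ring closure may be slower than protodesilylation of the enol ether (returning the methyl ketone) or than hydration or alkoxylation of the alkyne assisted by the C6 ester carbonyl. The fallback forms C8–C9 by cross-coupling. It sets out from 18: the tertiary hydroxyl is silylated (TESOTf, 2,6-lutidine, −78 °C) to the triethylsilyl ether F2. Markovnikov hydroiodination of the alkyne with 9-iodo-9-borabicyclo[3.3.1]nonane followed by AcOH gives the 2-iodoalkene F3. Intramolecular α-alkenylation of the ketone enolate (Pd(PPh3)4, KOPh, THF, 70 °C; oxidative addition of zerovalent palladium, then reductive elimination) comes back at 20.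

**Step 16.** Hydride may be delivered anti to the C1 methyl instead of anti to the C9 silyloxy group, giving the C10 epimer. The conformation of the seven-membered ring decides this and cannot be predicted with confidence. The fallback replaces substrate control by reagent control. It sets out from 23 and comes back at 24: Corey–Bakshi–Shibata reduction with catecholborane (which does not hydroborate the alkene at low temperature) and the oxazaborolidine enantiomer that, with the quaternary C1 flank as the large group, sends hydride to the methyl-bearing face. Any epimer can be returned to 23 by oxidation. No new compound is involved.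

**Step 14.** Oxidation may occur at the γ-terminus of the dienolate, the alkene may move into conjugation, the oxidant may approach from the methyl face, or the α-ketol may tautomerise. The fallback carries the C9 oxygen through the ring closure. It sets out from 19: Rubottom oxidation (m-CPBA, NaHCO3, CH2Cl2) gives the hydroxy ketone F4, and TBSCl with imidazole gives its silyl ether F5. TESOTf and Et3N give the bis-silyl enediol ether F6, and the cyclisation of step 13 then comes back at 23. The C9 configuration arises in the cyclisation and, being α to the ketone, may need equilibration with a mild base; this is the weak point of the fallback.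

**Step 6.** β-Hydride transfer from the isopropyl reagent may reduce the ketone, the metal aldolate may undergo retro-aldol cleavage, or addition may occur syn to the side chain. The fallback removes the free aldolate. It sets out from 12: TESCl and imidazole give the triethylsilyl ether F7, organocerium addition as in step 6 gives the tertiary alcohol F8, and PPTS in MeOH at 0 °C removes the secondary triethylsilyl group selectively and comes back at 13.

## Further compounds

F1 | step 5 | tert-butyl(dimethyl){[(1S)-1-methyl-3-(trimethylsilyloxy)cyclopent-2-en-1-yl]methoxy}silane | C[Si](C)(C)OC1=C[C@](C)(CC1)CO[Si](C)(C)C(C)(C)C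
F2 | step 13 | 1-[(1S,2S,3R)-1-methyl-2-[(1S)-1-(3-methylbutanoyloxy)but-3-yn-1-yl]-3-(propan-2-yl)-3-(triethylsilyloxy)cyclopentyl]ethan-1-one | C#CC[C@H](OC(=O)CC(C)C)[C@@H]2[C@](C)(CC[C@@]2(O[Si](CC)(CC)CC)C(C)C)C(C)=O
F3 | step 13 | 1-[(1S,2S,3R)-2-[(1S)-3-iodo-1-(3-methylbutanoyloxy)but-3-en-1-yl]-1-methyl-3-(propan-2-yl)-3-(triethylsilyloxy)cyclopentyl]ethan-1-one | C=C(I)C[C@H](OC(=O)CC(C)C)[C@@H]2[C@](C)(CC[C@@]2(O[Si](CC)(CC)CC)C(C)C)C(C)=O
F0 | step 16 | none | none
F4 | step 14 | 2-hydroxy-1-[(1S,2S,3R)-1-methyl-2-[(1S)-1-(3-methylbutanoyloxy)but-3-yn-1-yl]-3-(propan-2-yl)-3-(triethylsilyloxy)cyclopentyl]ethan-1-one | C#CC[C@H](OC(=O)CC(C)C)[C@@H]2[C@](C)(CC[C@@]2(O[Si](CC)(CC)CC)C(C)C)C(=O)CO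
F5 | step 14 | 2-(tert-butyldimethylsilyloxy)-1-[(1S,2S,3R)-1-methyl-2-[(1S)-1-(3-methylbutanoyloxy)but-3-yn-1-yl]-3-(propan-2-yl)-3-(triethylsilyloxy)cyclopentyl]ethan-1-one | C#CC[C@H](OC(=O)CC(C)C)[C@@H]2[C@](C)(CC[C@@]2(O[Si](CC)(CC)CC)C(C)C)C(=O)CO[Si](C)(C)C(C)(C)C
F6 | step 14 | (1S)-1-[(1S,2R,5S)-5-[2-(tert-butyldimethylsilyloxy)-1-(triethylsilyloxy)ethenyl]-5-methyl-2-(propan-2-yl)-2-(triethylsilyloxy)cyclopentyl]but-3-yn-1-yl 3-methylbutanoate (mixture of alkene geometries) | C#CC[C@H](OC(=O)CC(C)C)[C@@H]2[C@](C)(CC[C@@]2(O[Si](CC)(CC)CC)C(C)C)C(O[Si](CC)(CC)CC)=CO[Si](C)(C)C(C)(C)C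
F7 | step 6 | (2S,3S)-3-{[tert-butyl(dimethyl)silyl]oxymethyl}-3-methyl-2-[(1S)-1-(triethylsilyloxy)-4-(trimethylsilyl)but-3-yn-1-yl]cyclopentan-1-one | C[Si](C)(C)C#CC[C@H](O[Si](CC)(CC)CC)[C@@H]2[C@](C)(CCC2=O)CO[Si](C)(C)C(C)(C)C
F8 | step 6 | (1R,2S,3S)-3-{[tert-butyl(dimethyl)silyl]oxymethyl}-3-methyl-1-(propan-2-yl)-2-[(1S)-1-(triethylsilyloxy)-4-(trimethylsilyl)but-3-yn-1-yl]cyclopentan-1-ol | C[Si](C)(C)C#CC[C@H](O[Si](CC)(CC)CC)[C@@H]2[C@](C)(CC[C@@]2(O)C(C)C)CO[Si](C)(C)C(C)(C)C
A1 | alternative 1 | 6-ethenyl-7-methyl-1,4-dioxaspiro[4.4]non-6-ene | C=CC1=C(C)CCC12OCCO2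
A2 | alternative 1 | methyl 2-diazobut-3-enoate | C=CC(=[N+]=[N-])C(=O)OC
A3 | alternative 1 | methyl ester of 4,4-(ethylenedioxy)-1-methylbicyclo[5.3.0]deca-5,8-diene-8-carboxylic acid (daucane numbering, C1 configured as in 25) | COC(=O)C1=CC[C@@]2(C)CCC3(OCCO3)C2=CC1
A4 | alternative 2 | cis-fused decalin with C1 methyl, C6 tertiary hydroxyl at the ring fusion, C5 methanesulfonate, C4 triethylsilyl ether and isopropyl, C10 ethylene ketal (daucane numbering) | C1CC[C@]2(O)[C@@H](OS(C)(=O)=O)[C@](O[Si](CC)(CC)CC)(C(C)C)CC[C@]2(C)C13OCCO3
A5 | alternative 2 | trans-fused 10,10-(ethylenedioxy)-4-(triethylsilyloxy)-14-nordaucan-6-one | C1CC(=O)[C@@H]2[C@](C)(CC[C@@]2(O[Si](CC)(CC)CC)C(C)C)C3(OCCO3)C1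
A6 | alternative 3 | triethyl({1-[(1S,2S,3R)-1-methyl-2-[(1S)-1-(3-methylbutanoyloxy)but-3-yn-1-yl]-3-(propan-2-yl)-3-(triethylsilyloxy)cyclopentyl]ethenyl}oxy)silane | C#CC[C@H](OC(=O)CC(C)C)[C@@H]2[C@](C)(CC[C@@]2(O[Si](CC)(CC)CC)C(C)C)C(=C)O[Si](CC)(CC)CC
A7 | alternative 3 | (1S,4R,5S,6S)-6-(3-methylbutanoyloxy)-4-(triethylsilyloxy)dauc-8(14)-en-10-one | C=C1C[C@H](OC(=O)CC(C)C)[C@@H]2[C@](C)(CC[C@@]2(O[Si](CC)(CC)CC)C(C)C)C(=O)C1
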